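## Structural features

Coelenterazine (15) is an imidazo[1,2-a]pyrazin-3(7H)-one. A five-membered imidazolone (N1, C2, C3=O, N4, C8a) is fused along the N4–C8a bond to a six-membered dihydropyrazine (N4, C5, C6, N7–H, C8, C8a). The core carries a 4-hydroxybenzyl group on C2, a 4-hydroxyphenyl group on C6 and a benzyl group on C8. There is no stereocentre, so no stereochemical relationship has to be built; the only stereo-elements on the way are an arylidene geometry and a transient quaternary C8. The electron-rich core autoxidises readily, above all when deprotonated, and is open to reduction at C5=C6. It is most stable in acid, where it is a protonated, aromatic hydroxy-imidazopyrazinium ion. The real difficulty is therefore the regiocontrolled assembly of a pyrazine with three different substituents at the right oxidation level, followed by an endgame that exposes the finished core to acid only. The key step uses two facts. First, N1–C8a–N4–C3–C2 with the benzylic carbon on C2 is the skeleton of a 5-arylidene-2-thiohydantoin, whose amidine carbon C8a can carry a leaving group. Second, C8 with its benzyl group and N7 is the α-carbon of phenylalanine; since C8 (imine-type) and C8a (amidine) are both acceptor carbons in the heteroaromatic tautomer, joining them calls for reversed polarity at C8, which a 2-azaallyl anion supplies.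

## Logic of the disconnections

15 ⇒ 12. The C8–H bond is traced back to a C8–CO2tBu bond and the two phenolic O–H bonds to O–tBu bonds. Two hydrogens are relocated: the C2 benzylic CH2 becomes an arylidene CH, and N7–H/C5–H becomes C5H2 with N7=C6. The ester is what makes C8 acidic in the key step, and the arylidene blocks enolisation at C2 while storing the oxidation level. The gain is that the air-sensitive core is replaced by a stable, fully protected, non-aromatic bicycle. The demand is that one acid treatment cleaves three tert-butyl groups, releases CO2 and moves two protons, without base, oxidant or reductant.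

12 ⇒ 10. The C8–C8a bond is cut. It is the only carbon–carbon bond of the core that is not already present in a simple building block; all other ring bonds are C–N bonds. The cut opens the pyrazine ring, removes the quaternary centre and leaves an acyclic ketimine with a methylthio group on C8a. The forward step demands a nucleophilic C8, a leaving group on C8a, and ring closure at carbon in preference to every other mode.

10 ⇒ 8 + 9. The C6=N7 imine bond is cut. This separates the amino ester from the heterocyclic ketone, a convergent condensation. The demand is dehydration under conditions that spare three tert-butyl groups and the electrophilic C8a, and an imine geometry with the nitrogen substituent syn to the CH2 arm.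

8 ⇒ 4 + 7. The N4–C5 bond is cut. An activated primary halide alkylates an acidic ring N–H. The demand is attack by the amide-type nitrogen and not by N1 or oxygen, and a product that is stable to the base.

7 ⇒ 5. The C–Br bond is cut. The demand is α-monobromination without acid, because of the aryl tert-butyl ether.

4 ⇒ 3. The S–CH3 bond is cut. Sulfur is the softest nucleophilic site, so the leaving group for C8a is installed in one alkylation; the demand is to stop after one methyl group.

3 ⇒ 1 + 2. The exocyclic C=C bond is cut. The C2 side chain comes from an aldehyde and the remaining heteroatoms from a five-membered heterocycle; the demand is only that the thermodynamic Z isomer forms.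

## Other disconnections considered

Alternative 1: The imidazolone is removed first, at N1–C2 and N4–C3, by the classical condensation of coelenteramine A4 with keto acetal A5. The pyrazine of A4 is then opened at N7–C6 and N4–C8a. In the forward key step Rh2(O2CC7H15)4 turns the N-sulfonyl triazole A1 into an α-imino carbenoid, and the azirine A2 adds through nitrogen. The ylide opens to a 1,4-diazatriene, and 6π-electrocyclisation with loss of the sulfinic acid gives pyrazine ester A3.
- In favour: the positions of benzyl and aryl follow from the connectivity of A1 and A2, the step is catalytic and convergent, and the final acid condensation of A4 with A5 is the best-established entry to the luciferin.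
- Against: A3 is only a monocyclic pyrazine at the ester level. Saponification, a Curtius-type degradation and a forcing O-demethylation must follow, and A1, A2 and A5 each need their own short sequences, two of them through azides.
- Comparison: on mechanism this alternative is the better founded, since every stage is a documented reaction class and the chosen ring closure is not. On structure the chosen plan does more per step, because its key step delivers the whole bicycle at the correct oxidation level. On step economy the chosen plan is clearly ahead, seven steps against an estimated dozen.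

Alternative 2: The cut is N1=C8a. Pyrazinone A6 is acylated on the ring nitrogen with an α-azido acyl donor to give A7. PPh3 converts the azide into an iminophosphorane, whose nitrogen attacks the ring carbonyl C8a; loss of the phosphine oxide closes the imidazolone to the bis-silyl ether A8.
- In favour: A8 is the protected target itself, with a saturated benzyl group on C2, so no decarboxylation or arylidene isomerisation is needed. Aza-Wittig closure onto imide-type carbonyls is a known process under neutral conditions, and A6 is one condensation away from an amino acid amide and an aryl glyoxal.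
- Against: the ambident pyrazinone can be acylated on oxygen, A7 is an active amide that hands its acyl group to any nucleophile, and the C8a carbonyl is a weak electrophile. A8 must also be desilylated and freed from phosphine oxide, both on the air-sensitive core.
- Comparison: in precedent for the key step the alternative is better. In step count the two are about equal. On structure it builds the five-membered ring last on a preformed pyrazinone, whereas the chosen plan builds the six-membered ring last. The chosen plan has the better endgame, because deprotection and formation of the core coincide in acid.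

Alternative 3: The cuts are N4–C3 and N4–C8a, and the pyrazine is closed afterwards by imine formation at N7=C6. Dipeptide A9 and aldehyde A10 give, under Erlenmeyer conditions, the azlactone A11, whose phenol is acetylated in the process. Amino ketone A12 opens the lactone carbonyl, the new amide nitrogen recloses on the phenylalanine carbonyl with loss of water, and the base removes the acetate, giving imidazolone A13. Acid then removes the Boc group, the amine condenses with the ketone, and proton shifts lead to the target.
- In favour: the C8–C8a bond is phenylalanine's own bond, so the bond that the chosen plan must create by new chemistry is simply bought. All reaction types are standard, the arylidene stores the oxidation level in the same way, and three or four steps suffice.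
- Against: the Erlenmeyer condensation of a urethane-protected aminoacyl glycine in hot Ac2O is less secure than with simple acyl glycines. The free base of A12 self-condenses, and cyclodehydration onto a hindered, α-branched amide carbonyl needs hot basic conditions.
- Comparison: on step economy and on precedent this alternative is better than the chosen plan. On structure the two are equal, since both reach the same arylidene dihydro skeleton before the final proton shifts. The chosen plan offers only the avoidance of the self-condensing amino ketone and the new C–C bond construction. Alternative 3 is therefore kept as the fallback of the key step.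

Key step: step 6

Assumptions (chemistry):
- The target is coelenterazine, written as its 7H-tautomer.
- tert-Butyl ethers are chosen for both phenols so that they fall in the same acid step as the ester.
- Compounds 2 and 5 are taken as commercial, and 9 is used as the free base.
- The stereocentre of 9 is erased in step 6, so the racemic ester would serve equally.

## Route

Step 1
Reactants: 1 2-thiohydantoin (2-thioxoimidazolidin-4-one); 2 4-tert-butoxybenzaldehyde
Product: 3 (5Z)-5-[4-(tert-butoxy)benzylidene]-2-thioxoimidazolidin-4-one
Conditions: piperidine (0.3 equiv), EtOH, reflux; then H2O, AcOH to pH 6, filtration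
Reagents that add atoms: none
Why: Knoevenagel condensation at the doubly activated C5 methylene; the reversible conditions should deliver the thermodynamic Z isomer (aryl syn to N1, vinyl H syn to the C4 carbonyl), and the basic medium leaves the aryl tert-butyl ether untouched.

Step 2
Reactants: 3 (5Z)-5-[4-(tert-butoxy)benzylidene]-2-thioxoimidazolidin-4-one
Product: 4 (4Z)-4-[4-(tert-butoxy)benzylidene]-2-(methylsulfanyl)-1H-imidazol-5(4H)-one (N–H on the nitrogen next to the carbonyl)
Conditions: MeI (1.05 equiv), K2CO3 (1.0 equiv), DMF, 0 °C → rt
Reagents that add atoms: iodomethane CI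
Why: S-alkylation of the thiohydantoin anion, whose soft sulfur is its most nucleophilic site; limiting MeI to one equivalent should prevent N-methylation.

Step 3
Reactants: 5 4'-tert-butoxyacetophenone [1-(4-tert-butoxyphenyl)ethanone]
Product: 7 2-bromo-1-(4-tert-butoxyphenyl)ethanone, via trimethylsilyl enol ether 6 (not isolated)
Conditions: LiN(SiMe3)2, THF, −78 °C; Me3SiCl, −78 → 0 °C; then NBS, NaHCO3, THF, 0 °C
Reagents that add atoms: N-bromosuccinimide O=C1CCC(=O)N1Br
Why: α-Bromination of a ketone through its silyl enol ether; the medium stays neutral, so no HBr arises that could cleave the aryl tert-butyl ether, and only one bromine can be introduced.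

Step 4
Reactants: 4 (4Z)-4-[4-(tert-butoxy)benzylidene]-2-(methylsulfanyl)-1H-imidazol-5(4H)-one; 7 2-bromo-1-(4-tert-butoxyphenyl)ethanone
Product: 8 (4Z)-4-[4-(tert-butoxy)benzylidene]-1-[2-(4-tert-butoxyphenyl)-2-oxoethyl]-2-(methylsulfanyl)-1H-imidazol-5(4H)-one
Conditions: K2CO3 (1.2 equiv), MeCN, 0 °C → rt
Reagents that add atoms: none
Why: SN2 N-alkylation of the imidazolone anion by an activated α-bromoketone; the amide-type nitrogen should react because N1 is flanked by the methylthio group and the syn aryl ring, and the mild base and low temperature limit enolisation of the product.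

Step 5
Reactants: 8 (4Z)-4-[4-(tert-butoxy)benzylidene]-1-[2-(4-tert-butoxyphenyl)-2-oxoethyl]-2-(methylsulfanyl)-1H-imidazol-5(4H)-one; 9 L-phenylalanine tert-butyl ester [tert-butyl (2S)-2-amino-3-phenylpropanoate]
Product: 10 tert-butyl (2S)-2-[[1-(4-tert-butoxyphenyl)-2-[(4Z)-4-(4-tert-butoxybenzylidene)-2-(methylsulfanyl)-5-oxo-4,5-dihydro-1H-imidazol-1-yl]ethylidene]amino]-3-phenylpropanoate (C=N geometry not fixed; the isomer with the nitrogen substituent anti to the aryl group should predominate)
Conditions: 9 (1.2 equiv), Et3N (4 equiv), TiCl4 (0.6 equiv), CH2Cl2, −10 °C → rt; filtration through Celite and basic Al2O3, used crude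
Reagents that add atoms: none
Why: Weingarten-type ketimine formation, in which TiCl4 activates the ketone and binds the water irreversibly; the excess of amine buffers the Lewis acid so that the tert-butyl groups should survive, and the hindered amine should not displace the methylthio group at this temperature.

Step 6
Reactants: 10 tert-butyl (2S)-2-[[1-(4-tert-butoxyphenyl)-2-[(4Z)-4-(4-tert-butoxybenzylidene)-2-(methylsulfanyl)-5-oxo-4,5-dihydro-1H-imidazol-1-yl]ethylidene]amino]-3-phenylpropanoate
Product: 12 tert-butyl (2Z)-8-benzyl-2-(4-tert-butoxybenzylidene)-6-(4-tert-butoxyphenyl)-3-oxo-2,3,5,8-tetrahydroimidazo[1,2-a]pyrazine-8-carboxylate (racemic at C8), via potassium 2-azaallyl species 11 (not isolated)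
Conditions: KOtBu (1.05 equiv), THF (0.02 M), −40 → 0 °C, Ar; then aq NH4Cl
Reagents that add atoms: none
Why: Proposed new method: KOtBu removes the α-proton of the phenylalanine unit of 10, the most acidic C–H because its anion is shared by the ester and the C=N bond, and the 2-azaallyl species 11 adds through C8 to the amidine carbon C8a to give an N1-centred aza-enolate that expels methanethiolate, the best leaving group on that carbon (addition–elimination at sp2 carbon). The closest known reaction types are the C-alkylation and C-arylation of amino-ester Schiff-base anions and the displacement of the 2-alkylthio group of imidazol-4-ones by amines. The pyrazine ring closes in a 6-exo-trig mode with respect to C8a=N1, with the azaallyl unit inside the new ring (enolendo-type), which is geometrically allowed for a six-membered ring. The new stereocentre, quaternary C8, is formed without a controlling element and therefore as a racemate, which is harmless because C8 becomes sp2 again in step 7. The step needs site selectivity: C6 and C5 of the anion could only close four- and three-membered rings, the imine lone pair points away from C8a in the ketimine geometry that places C8 syn to the CH2 arm, and addition to the C3 carbonyl, also through a six-membered transition state, gives an alkoxide without a leaving group that can only revert. Irreversible loss of thiolate should therefore drain the equilibrating anions into 12. Low temperature, high dilution and one equivalent of base are chosen to hold back Michael addition to the arylidene of a second molecule and deprotonation of 12 at C5.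

Step 7
Reactants: 12 tert-butyl (2Z)-8-benzyl-2-(4-tert-butoxybenzylidene)-6-(4-tert-butoxyphenyl)-3-oxo-2,3,5,8-tetrahydroimidazo[1,2-a]pyrazine-8-carboxylate
Product: 15 coelenterazine [8-benzyl-2-(4-hydroxybenzyl)-6-(4-hydroxyphenyl)imidazo[1,2-a]pyrazin-3(7H)-one], via 8-carboxylic acid 13 (not isolated), via decarboxylated arylidene tautomer 14 (not isolated)
Conditions: anhydrous TFA/CH2Cl2 (1:1), anisole (10 equiv), Ar, 0 °C → rt; concentrate; degassed EtOH, 40 °C; precipitation with degassed Et2O
Reagents that add atoms: none
Why: Acidolysis removes the tert-butyl ester and both aryl tert-butyl ethers as isobutene, with anisole as cation scavenger. Acid 13 is both a β-imino acid and an amino acid Schiff base, so loss of CO2 leaves a doubly stabilised carbanion equivalent at C8. Imine–enamine proton shifts (N1–H to the arylidene carbon, C5–H to N7) should then end in the protonated, aromatic form of 15, which is the form most resistant to autoxidation.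

## Compound list

1 | 2-thiohydantoin (2-thioxoimidazolidin-4-one) | S=C1NCC(=O)N1 | starting material
2 | 4-tert-butoxybenzaldehyde | O=Cc1ccc(OC(C)(C)C)cc1 | starting material
3 | (5Z)-5-[4-(tert-butoxy)benzylidene]-2-thioxoimidazolidin-4-one | S=C1N/C(=C\c2ccc(OC(C)(C)C)cc2)C(=O)N1 | intermediate
4 | (4Z)-4-[4-(tert-butoxy)benzylidene]-2-(methylsulfanyl)-1H-imidazol-5(4H)-one | CSC1=N/C(=C\c2ccc(OC(C)(C)C)cc2)C(=O)N1 | intermediate
5 | 4'-tert-butoxyacetophenone | CC(=O)c1ccc(OC(C)(C)C)cc1 | starting material
6 | {[1-(4-tert-butoxyphenyl)ethenyl]oxy}trimethylsilane | C=C(O[Si](C)(C)C)c1ccc(OC(C)(C)C)cc1 | intermediate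
7 | 2-bromo-1-(4-tert-butoxyphenyl)ethanone | O=C(CBr)c1ccc(OC(C)(C)C)cc1 | intermediate
8 | (4Z)-4-[4-(tert-butoxy)benzylidene]-1-[2-(4-tert-butoxyphenyl)-2-oxoethyl]-2-(methylsulfanyl)-1H-imidazol-5(4H)-one | CSC1=N/C(=C\c2ccc(OC(C)(C)C)cc2)C(=O)N1CC(=O)c1ccc(OC(C)(C)C)cc1 | intermediate
9 | L-phenylalanine tert-butyl ester, tert-butyl (2S)-2-amino-3-phenylpropanoate | N[C@@H](Cc1ccccc1)C(=O)OC(C)(C)C | starting material
10 | tert-butyl (2S)-2-[[1-(4-tert-butoxyphenyl)-2-[(4Z)-4-(4-tert-butoxybenzylidene)-2-(methylsulfanyl)-5-oxo-4,5-dihydro-1H-imidazol-1-yl]ethylidene]amino]-3-phenylpropanoate | CSC1=N/C(=C\c2ccc(OC(C)(C)C)cc2)C(=O)N1CC(=N[C@@H](Cc1ccccc1)C(=O)OC(C)(C)C)c1ccc(OC(C)(C)C)cc1 | intermediate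
11 | potassium 2-azaallyl species of 10 (carbanion at the former phenylalanine α-carbon, potassium salt) | CSC1=N/C(=C\c2ccc(OC(C)(C)C)cc2)C(=O)N1CC(=N[C-](Cc1ccccc1)C(=O)OC(C)(C)C)c1ccc(OC(C)(C)C)cc1.[K+] | intermediate
12 | tert-butyl (2Z)-8-benzyl-2-(4-tert-butoxybenzylidene)-6-(4-tert-butoxyphenyl)-3-oxo-2,3,5,8-tetrahydroimidazo[1,2-a]pyrazine-8-carboxylate, racemic at C8 | CC(C)(C)OC(=O)C1(Cc2ccccc2)N=C(c2ccc(OC(C)(C)C)cc2)CN2C(=O)/C(=C/c3ccc(OC(C)(C)C)cc3)N=C12 | intermediate
13 | (2Z)-8-benzyl-2-(4-hydroxybenzylidene)-6-(4-hydroxyphenyl)-3-oxo-2,3,5,8-tetrahydroimidazo[1,2-a]pyrazine-8-carboxylic acid, racemic at C8 | OC(=O)C1(Cc2ccccc2)N=C(c2ccc(O)cc2)CN2C(=O)/C(=C/c3ccc(O)cc3)N=C12 | intermediate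
14 | (2Z)-8-benzyl-2-(4-hydroxybenzylidene)-6-(4-hydroxyphenyl)-1,5-dihydroimidazo[1,2-a]pyrazin-3(2H)-one | O=C1/C(=C/c2ccc(O)cc2)NC2=C(Cc3ccccc3)N=C(c3ccc(O)cc3)CN12 | intermediate
15 | coelenterazine, 8-benzyl-2-(4-hydroxybenzyl)-6-(4-hydroxyphenyl)imidazo[1,2-a]pyrazin-3(7H)-one | O=c1c(Cc2ccc(O)cc2)nc2c(Cc3ccccc3)[nH]c(-c3ccc(O)cc3)cn1-2 | target

## Step count and least certain steps

Total step count: 7. Longest linear sequence: 6 steps (steps 1, 2, 4, 5, 6 and 7, starting from 1); step 3 is a one-step side branch.

Step 6 (key step, proposed new method). The most likely failure is that ring closure at carbon is outrun by other processes. The hindered quaternary centre forms slowly, so the anion may instead undergo a 1,3-proton shift to the isomeric imine, or close through the imine nitrogen to a five-membered ring after C=N isomerisation. It may also add to the arylidene of a second molecule, or the base may add to C8a. The fallback takes the C8–C8a bond from phenylalanine itself, using known reaction types. Aldehyde 2 is condensed with N-Boc-L-phenylalanylglycine (A9) under Erlenmeyer–Plöchl conditions (Ac2O, NaOAc, 80 °C) to give the azlactone tert-butyl N-[(1S)-1-[(4Z)-4-(4-tert-butoxybenzylidene)-5-oxo-4,5-dihydro-1,3-oxazol-2-yl]-2-phenylethyl]carbamate F1. Aminolysis with the hydrochloride of 2-amino-1-(4-hydroxyphenyl)ethanone (A12) and Et3N, followed by cyclodehydration (K2CO3, EtOH, reflux), should convert it into the imidazolone tert-butyl N-[(1S)-1-[(4Z)-4-(4-tert-butoxybenzylidene)-1-[2-(4-hydroxyphenyl)-2-oxoethyl]-5-oxo-4,5-dihydro-1H-imidazol-2-yl]-2-phenylethyl]carbamate F2. Anhydrous TFA with anisole then removes the Boc and tert-butyl groups, the liberated amine closes on the ketone, and the proton shifts of step 7 should follow. This fallback sets out from 2 and returns to the route at 15.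

Step 5. The most likely failures are loss of tert-butyl groups to the Lewis acid, slow condensation of the α-branched amine with an aryl ketone, hydrolysis of the ketimine on isolation, and thermal ring closure through nitrogen if the product is warmed. The fallback forms the C=N bond without acid and without releasing water. Amine 9 is converted by diazo transfer (imidazole-1-sulfonyl azide hydrogen sulfate, CuSO4 cat., K2CO3, MeOH) into tert-butyl (2S)-2-azido-3-phenylpropanoate F3. Staudinger reaction with PMe3 in THF gives the iminophosphorane tert-butyl (2S)-3-phenyl-2-[(trimethyl-λ5-phosphanylidene)amino]propanoate F4. Aza-Wittig reaction of F4 with ketone 8 (THF, rt to 40 °C) should give the ketimine. This fallback sets out from 9 and returns at 10.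

Step 7. The most likely failures are autoxidation of the electron-rich core during concentration and isolation, and stalling of the proton shifts at the arylidene stage. The fallback purifies at the air-stable dehydro level and restores the oxidation state last. After the acidolysis of 12 the crude material is deliberately dehydrogenated (MnO2, CH2Cl2/MeOH) to dehydrocoelenterazine, (2Z)-8-benzyl-2-(4-hydroxybenzylidene)-6-(4-hydroxyphenyl)imidazo[1,2-a]pyrazin-3(2H)-one F5, which can be chromatographed and crystallised in air. Conjugate reduction with NaBH4 in degassed MeOH/CH2Cl2 at 0 °C, followed by acidification under argon, should return the luciferin. This fallback sets out from 12 and returns at 15.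

Step 4. The most likely failures are alkylation on the wrong atom of the ambident anion (N1 or the carbonyl oxygen) and base-induced over-reaction of the product, namely enolisation of the new ketone and closure of the enolate oxygen on C2 with loss of methanethiol. The fallback forms the N–C bond without base. Bromoketone 7 is converted with HCO2Na in aqueous EtOH (reflux) into 1-(4-tert-butoxyphenyl)-2-hydroxyethanone F6. F6 is then joined to the acidic N–H of 4 under Mitsunobu conditions (PPh3, diisopropyl azodicarboxylate, THF, 0 °C). This fallback sets out from 7 and returns at 8.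

## Further compounds

F1 | step 6 | tert-butyl N-[(1S)-1-[(4Z)-4-(4-tert-butoxybenzylidene)-5-oxo-4,5-dihydro-1,3-oxazol-2-yl]-2-phenylethyl]carbamate | O=C1OC(=N/C1=C\c1ccc(OC(C)(C)C)cc1)[C@H](Cc1ccccc1)NC(=O)OC(C)(C)C
F2 | step 6 | tert-butyl N-[(1S)-1-[(4Z)-4-(4-tert-butoxybenzylidene)-1-[2-(4-hydroxyphenyl)-2-oxoethyl]-5-oxo-4,5-dihydro-1H-imidazol-2-yl]-2-phenylethyl]carbamate | CC(C)(C)OC(=O)N[C@@H](Cc1ccccc1)C1=N/C(=C\c2ccc(OC(C)(C)C)cc2)C(=O)N1CC(=O)c1ccc(O)cc1
F3 | step 5 | tert-butyl (2S)-2-azido-3-phenylpropanoate | [N-]=[N+]=N[C@@H](Cc1ccccc1)C(=O)OC(C)(C)C
F4 | step 5 | tert-butyl (2S)-3-phenyl-2-[(trimethyl-λ5-phosphanylidene)amino]propanoate | CP(C)(C)=N[C@@H](Cc1ccccc1)C(=O)OC(C)(C)C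
F5 | step 7 | dehydrocoelenterazine, (2Z)-8-benzyl-2-(4-hydroxybenzylidene)-6-(4-hydroxyphenyl)imidazo[1,2-a]pyrazin-3(2H)-one | O=C1/C(=C/c2ccc(O)cc2)N=C2C(Cc3ccccc3)=NC(c3ccc(O)cc3)=CN12
F6 | step 4 | 1-(4-tert-butoxyphenyl)-2-hydroxyethanone | O=C(CO)c1ccc(OC(C)(C)C)cc1
A1 | alternative 1 | 4-(4-methoxyphenyl)-1-(4-methylbenzenesulfonyl)-1H-1,2,3-triazole | COc1ccc(cc1)-c1cn(nn1)S(=O)(=O)c1ccc(C)cc1
A2 | alternative 1 | methyl 3-benzyl-2H-azirine-2-carboxylate (racemic) | COC(=O)C1N=C1Cc1ccccc1
A3 | alternative 1 | methyl 3-benzyl-5-(4-methoxyphenyl)pyrazine-2-carboxylate | COC(=O)c1ncc(-c2ccc(OC)cc2)nc1Cc1ccccc1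
A4 | alternative 1 | coelenteramine, 3-benzyl-5-(4-hydroxyphenyl)pyrazin-2-amine | Nc1ncc(-c2ccc(O)cc2)nc1Cc1ccccc1
A5 | alternative 1 | 1,1-diethoxy-3-(4-hydroxyphenyl)propan-2-one | CCOC(OCC)C(=O)Cc1ccc(O)cc1
A6 | alternative 2 | 3-benzyl-5-[4-(tert-butyldimethylsilyloxy)phenyl]pyrazin-2(1H)-one | O=c1[nH]cc(-c2ccc(O[Si](C)(C)C(C)(C)C)cc2)nc1Cc1ccccc1
A7 | alternative 2 | 1-[2-azido-3-[4-(tert-butyldimethylsilyloxy)phenyl]propanoyl]-3-benzyl-5-[4-(tert-butyldimethylsilyloxy)phenyl]pyrazin-2(1H)-one (configuration at the azide-bearing carbon immaterial) | [N-]=[N+]=NC(Cc1ccc(O[Si](C)(C)C(C)(C)C)cc1)C(=O)n1cc(-c2ccc(O[Si](C)(C)C(C)(C)C)cc2)nc(Cc2ccccc2)c1=O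
A8 | alternative 2 | 8-benzyl-2-[4-(tert-butyldimethylsilyloxy)benzyl]-6-[4-(tert-butyldimethylsilyloxy)phenyl]imidazo[1,2-a]pyrazin-3(7H)-one | O=c1c(Cc2ccc(O[Si](C)(C)C(C)(C)C)cc2)nc2c(Cc3ccccc3)[nH]c(-c3ccc(O[Si](C)(C)C(C)(C)C)cc3)cn1-2
A9 | alternative 3 | N-Boc-L-phenylalanylglycine | CC(C)(C)OC(=O)N[C@@H](Cc1ccccc1)C(=O)NCC(=O)O
A10 | alternative 3 | 4-hydroxybenzaldehyde | O=Cc1ccc(O)cc1
A11 | alternative 3 | 4-[(Z)-[2-[(1S)-1-[(tert-butoxycarbonyl)amino]-2-phenylethyl]-5-oxo-1,3-oxazol-4(5H)-ylidene]methyl]phenyl acetate | O=C1OC(=N/C1=C\c1ccc(OC(C)=O)cc1)[C@H](Cc1ccccc1)NC(=O)OC(C)(C)C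
A12 | alternative 3 | 2-amino-1-(4-hydroxyphenyl)ethanone | NCC(=O)c1ccc(O)cc1
A13 | alternative 3 | tert-butyl N-[(1S)-1-[(4Z)-4-(4-hydroxybenzylidene)-5-oxo-1-[2-(4-hydroxyphenyl)-2-oxoethyl]-4,5-dihydro-1H-imidazol-2-yl]-2-phenylethyl]carbamate | CC(C)(C)OC(=O)N[C@@H](Cc1ccccc1)C1=N/C(=C\c2ccc(O)cc2)C(=O)N1CC(=O)c1ccc(O)cc1
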